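**Plan**

1. Retrosynthesis, first cut: the two interflavanyl bonds (C4 of each upper unit to C8 and to C6 of the lower A ring). This gives 4′-O-methyl-(+)-catechin 23 and two molecules of one extender, (+)-mollisacacidin 11.
2. Second cut, in the pyran ring of the extender (and likewise of 23): O1–C8a and C2–C3 together, a formal [4+2] back to a 2-fluoroaryl benzyloxymethyl ketone (C8a–C4a–C4–C3) and the B-ring aldehyde (C2=O1).
3. Enabling feature: C4 of the pyran ring lies between C3 and C4a and is ortho to C8a. As a ketone it makes C3 an enol nucleophile and C8a–F an SNAr site, and the A-ring oxygens (C7; also C5 in 23) are meta to C8a, so they put no charge on the attacked carbon. C4 is also the carbon that must later ionise, so the helper carbonyl is used up: reduced to the leaving 4-OH in 11, hydrogenolysed to CH2 in 23.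
4. Forward order: ketone → enol silane → one-pot aldol/SNAr closure of the pyranone ring → debenzylation and C4 reduction (11). The same sequence with O-benzylisovanillin gives 23. One acid-catalysed double condensation then joins 23 with two 11 (C8 first, then C6).
5. Stereochemistry: C2 from the chiral Lewis acid in the aldol; C3 by equilibration α to the C4 ketone (2,3-trans); C4 of both upper units by attack of the phloroglucinol ring anti to the 3-OH of the flavan-4-yl cation (3,4-trans).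

Key step: step 3

Remark: 1, 2, 6, 12 and 18 are taken as purchased. The ring-forming event is run once on the extender at the C4-ketone level and the product serves both upper units. In steps 3 and 10 the catalyst antipode is the one that sends the enol silane to the Si face of the aldehyde, which gives 2R.

Step 1
Reactants: 1 4-(benzyloxy)-1-bromo-2-fluorobenzene; 2 2-(benzyloxy)-N-methoxy-N-methylacetamide
Product: 4 2-(benzyloxy)-1-[4-(benzyloxy)-2-fluorophenyl]ethan-1-one, via arylmagnesium chloride 3 (not isolated)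
Conditions: i-PrMgCl·LiCl (1.1 equiv), THF, −20 °C; then 2, −20 → 0 °C; aq NH4Cl
Reagents that add atoms: none
Why: Br/Mg exchange followed by Weinreb ketone synthesis; the chelated tetrahedral adduct stops at the ketone, and the o-fluoroaryl Grignard reagent is kept at or below 0 °C so that it does not collapse to an aryne.

Step 2
Reactants: 4 2-(benzyloxy)-1-[4-(benzyloxy)-2-fluorophenyl]ethan-1-one
Product: 5 (Z)-{[2-(benzyloxy)-1-[4-(benzyloxy)-2-fluorophenyl]ethenyl]oxy}trimethylsilane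
Conditions: TMSOTf (1.2 equiv), Et3N (1.5 equiv), CH2Cl2, 0 °C; used crude
Reagents that add atoms: trimethylsilyl trifluoromethanesulfonate C[Si](C)(C)OS(=O)(=O)C(F)(F)F
Why: Soft enolisation and O-silylation of an α-alkoxy aryl ketone should give the Z enol silane; its geometry is not critical for the next step.

Step 3
Reactants: 5 (Z)-{[2-(benzyloxy)-1-[4-(benzyloxy)-2-fluorophenyl]ethenyl]oxy}trimethylsilane; 6 3,4-bis(benzyloxy)benzaldehyde
Product: 9 (2R,3R)-3,7-bis(benzyloxy)-2-[3,4-bis(benzyloxy)phenyl]-2,3-dihydro-4H-chromen-4-one, via syn-silyl aldol 7 (not isolated), via 2,3-cis-flavanone 8 (not isolated)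
Conditions: chiral (acyloxy)borane catalyst from mono(2,6-diisopropoxybenzoyl)tartaric acid and BH3·THF (20 mol %), EtCN, −78 °C; then CsF (0.5 equiv), DMF, −40 → 20 °C, same flask; pH 7 buffer
Reagents that add atoms: none
Why: A chiral-Lewis-acid Mukaiyama aldol joins C3 of 5 to the aldehyde carbon (C2–C3) with silyl transfer to give 7; catalytic fluoride then frees the C2 alkoxide, which displaces the C8a fluoride activated by the ortho C4 ketone (O1–C8a) and releases fluoride again as Me3SiF. The closest known reaction types are the enantioselective Lewis-acid-catalysed Mukaiyama aldol of ketone enol silanes with aryl aldehydes and the fluoride-catalysed SNAr etherification of silyl ethers with activated aryl fluorides. The pyranone ring closes by 6-exo-trig addition–elimination at C8a. C2 is set by the catalyst (Si-face attack on the aldehyde). C3, α to the C4 ketone, is set thermodynamically: the cis isomer 8 from the syn aldol should epimerise in the basic fluoride medium to the diequatorial 2,3-trans 9. The step needs ring closure to outrun retro-aldol and arylation by the C2 oxygen only; the ortho acyl group, with the C7 oxygen meta to C8a, should secure the first and the benzyl ether on the C3 oxygen the second.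

Step 4
Reactants: 9 (2R,3R)-3,7-bis(benzyloxy)-2-[3,4-bis(benzyloxy)phenyl]-2,3-dihydro-4H-chromen-4-one
Product: 10 (+)-fustin [(2R,3R)-2-(3,4-dihydroxyphenyl)-3,7-dihydroxy-2,3-dihydro-4H-chromen-4-one]
Conditions: H2 (1 atm), 10% Pd/C, THF–MeOH, 20 °C
Reagents that add atoms: none
Why: Catalytic hydrogenolysis of the four benzyl ethers under neutral conditions; the aryl ketone, vinylogous to two ring oxygens, and the C2 and C3 stereocentres should be untouched.

Step 5
Reactants: 10 (+)-fustin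
Product: 11 (+)-mollisacacidin [(2R,3S,4R)-2-(3,4-dihydroxyphenyl)-3,4-dihydro-2H-chromene-3,4,7-triol]
Conditions: NaBH4 (excess), EtOH, 0 → 20 °C
Reagents that add atoms: none
Why: Borohydride reduction of the C4 ketone of a trans-dihydroflavonol should give mainly the 3,4-trans diol; the C4 configuration is immaterial because both epimers ionise to the same cation in step 13.

Step 6
Reactants: 12 5-fluorobenzene-1,3-diol
Product: 13 1,3-bis(benzyloxy)-5-fluorobenzene
Conditions: BnBr (2.2 equiv), K2CO3, DMF, 20 °C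
Reagents that add atoms: benzyl bromide BrCc1ccccc1
Why: Williamson etherification of both phenols.

Step 7
Reactants: 13 1,3-bis(benzyloxy)-5-fluorobenzene
Product: 14 1,5-bis(benzyloxy)-2-bromo-3-fluorobenzene
Conditions: NBS (1.0 equiv), MeCN, 0 °C
Reagents that add atoms: N-bromosuccinimide O=C1CCC(=O)N1Br
Why: Electrophilic aromatic bromination should go to the carbon para to one benzyloxy group and between OBn and the small fluorine, not to the crowded carbon between the two benzyloxy groups.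

Step 8
Reactants: 14 1,5-bis(benzyloxy)-2-bromo-3-fluorobenzene; 2 2-(benzyloxy)-N-methoxy-N-methylacetamide
Product: 16 2-(benzyloxy)-1-[2,4-bis(benzyloxy)-6-fluorophenyl]ethan-1-one, via arylmagnesium chloride 15 (not isolated)
Conditions: i-PrMgCl·LiCl (1.1 equiv), THF, −15 °C; then 2, −15 → 0 °C; aq NH4Cl
Reagents that add atoms: none
Why: Br/Mg exchange (helped by the ortho F and OBn) and Weinreb ketone synthesis, as in step 1.

Step 9
Reactants: 16 2-(benzyloxy)-1-[2,4-bis(benzyloxy)-6-fluorophenyl]ethan-1-one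
Product: 17 (Z)-{[2-(benzyloxy)-1-[2,4-bis(benzyloxy)-6-fluorophenyl]ethenyl]oxy}trimethylsilane
Conditions: TMSOTf (1.2 equiv), Et3N (1.5 equiv), CH2Cl2, 0 °C; used crude
Reagents that add atoms: trimethylsilyl trifluoromethanesulfonate C[Si](C)(C)OS(=O)(=O)C(F)(F)F
Why: Soft enolisation and O-silylation, as in step 2.

Step 10
Reactants: 17 (Z)-{[2-(benzyloxy)-1-[2,4-bis(benzyloxy)-6-fluorophenyl]ethenyl]oxy}trimethylsilane; 18 3-(benzyloxy)-4-methoxybenzaldehyde
Product: 21 (2R,3R)-3,5,7-tris(benzyloxy)-2-[3-(benzyloxy)-4-methoxyphenyl]-2,3-dihydro-4H-chromen-4-one, via syn-silyl aldol 19 (not isolated), via 2,3-cis-flavanone 20 (not isolated)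
Conditions: chiral (acyloxy)borane catalyst as in step 3 (20 mol %), EtCN, −78 → −60 °C; then CsF (0.5 equiv), DMF, −20 → 30 °C, same flask; pH 7 buffer
Reagents that add atoms: none
Why: The same Mukaiyama aldol/fluoride-relayed SNAr annulation as step 3; C2 comes from the catalyst and C3 from equilibration to 2,3-trans, and the C5 and C7 oxygens are again meta to the fluorine-bearing carbon.

Step 11
Reactants: 21 (2R,3R)-3,5,7-tris(benzyloxy)-2-[3-(benzyloxy)-4-methoxyphenyl]-2,3-dihydro-4H-chromen-4-one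
Product: 22 (2R,3S,4R)-3,5,7-tris(benzyloxy)-2-[3-(benzyloxy)-4-methoxyphenyl]-3,4-dihydro-2H-chromen-4-ol
Conditions: NaBH4, THF–MeOH, 0 °C
Reagents that add atoms: none
Why: Borohydride reduction of the C4 ketone; the new C4 centre (3,4-trans expected) is removed in the next step, so its configuration does not matter.

Step 12
Reactants: 22 (2R,3S,4R)-3,5,7-tris(benzyloxy)-2-[3-(benzyloxy)-4-methoxyphenyl]-3,4-dihydro-2H-chromen-4-ol
Product: 23 4′-O-methyl-(+)-catechin [(2R,3S)-2-(3-hydroxy-4-methoxyphenyl)-3,4-dihydro-2H-chromene-3,5,7-triol]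
Conditions: H2 (1 atm), Pd(OH)2/C, EtOAc–MeOH, 20 °C
Reagents that add atoms: none
Why: One catalytic hydrogenolysis should cleave the four benzyl ethers and the doubly oxygen-activated benzylic C4–OH (the classical flavan-3,4-diol to flavan-3-ol conversion) without touching C2 or C3.

Step 13
Reactants: 23 4′-O-methyl-(+)-catechin; 11 (+)-mollisacacidin (2.2 equiv)
Product: 25 (−)-fisetinidol-(4α→8)-[(−)-fisetinidol-(4α→6)]-4′-O-methyl-(+)-catechin, via [4,8]-biflavanoid 24 (not isolated)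
Conditions: 0.1 M aq HCl, EtOH cosolvent, N2, 20 °C; Sephadex LH-20 then RP-HPLC
Reagents that add atoms: none
Why: Acid-catalysed Friedel–Crafts-type flavan-4-yl cation coupling (the biomimetic proanthocyanidin condensation); the cation from 11, stabilised by the 7-OH and O1, should be attacked by the phloroglucinol ring of 23 at C8 and then C6, each time anti to the 3-OH, giving the 3,4-trans (4S) bonds, with minor 4β-linked isomers removed by chromatography.

**Compound list**

1 | 4-(benzyloxy)-1-bromo-2-fluorobenzene | Brc1ccc(OCc2ccccc2)cc1F | starting material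
2 | 2-(benzyloxy)-N-methoxy-N-methylacetamide | CON(C)C(=O)COCc1ccccc1 | starting material
3 | [4-(benzyloxy)-2-fluorophenyl]magnesium chloride (LiCl complex) | Cl[Mg]c1ccc(OCc2ccccc2)cc1F | intermediate
4 | 2-(benzyloxy)-1-[4-(benzyloxy)-2-fluorophenyl]ethan-1-one | O=C(COCc1ccccc1)c1ccc(OCc2ccccc2)cc1F | intermediate
5 | (Z)-{[2-(benzyloxy)-1-[4-(benzyloxy)-2-fluorophenyl]ethenyl]oxy}trimethylsilane | C[Si](C)(C)O/C(=C\OCc1ccccc1)c1ccc(OCc2ccccc2)cc1F | intermediate
6 | 3,4-bis(benzyloxy)benzaldehyde | O=Cc1ccc(OCc2ccccc2)c(OCc2ccccc2)c1 | starting material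
7 | (2S,3R)-2-(benzyloxy)-1-[4-(benzyloxy)-2-fluorophenyl]-3-[3,4-bis(benzyloxy)phenyl]-3-[(trimethylsilyl)oxy]propan-1-one (syn) | O=C(c1ccc(OCc2ccccc2)cc1F)[C@@H](OCc1ccccc1)[C@H](O[Si](C)(C)C)c1ccc(OCc2ccccc2)c(OCc2ccccc2)c1 | intermediate
8 | (2R,3S)-3,7-bis(benzyloxy)-2-[3,4-bis(benzyloxy)phenyl]-2,3-dihydro-4H-chromen-4-one (2,3-cis) | O=C1[C@@H](OCc2ccccc2)[C@@H](c2ccc(OCc3ccccc3)c(OCc3ccccc3)c2)Oc2cc(OCc3ccccc3)ccc21 | intermediate
9 | (2R,3R)-3,7-bis(benzyloxy)-2-[3,4-bis(benzyloxy)phenyl]-2,3-dihydro-4H-chromen-4-one (2,3-trans) | O=C1[C@H](OCc2ccccc2)[C@@H](c2ccc(OCc3ccccc3)c(OCc3ccccc3)c2)Oc2cc(OCc3ccccc3)ccc21 | intermediate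
10 | (+)-fustin, (2R,3R)-2-(3,4-dihydroxyphenyl)-3,7-dihydroxy-2,3-dihydro-4H-chromen-4-one | O=C1[C@H](O)[C@@H](c2ccc(O)c(O)c2)Oc2cc(O)ccc21 | intermediate
11 | (+)-mollisacacidin, (2R,3S,4R)-2-(3,4-dihydroxyphenyl)-3,4-dihydro-2H-chromene-3,4,7-triol | O[C@@H]1c2ccc(O)cc2O[C@H](c2ccc(O)c(O)c2)[C@H]1O | intermediate
12 | 5-fluorobenzene-1,3-diol | Oc1cc(O)cc(F)c1 | starting material
13 | 1,3-bis(benzyloxy)-5-fluorobenzene | Fc1cc(OCc2ccccc2)cc(OCc2ccccc2)c1 | intermediate
14 | 1,5-bis(benzyloxy)-2-bromo-3-fluorobenzene | Fc1cc(OCc2ccccc2)cc(OCc2ccccc2)c1Br | intermediate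
15 | [2,4-bis(benzyloxy)-6-fluorophenyl]magnesium chloride (LiCl complex) | Cl[Mg]c1c(F)cc(OCc2ccccc2)cc1OCc1ccccc1 | intermediate
16 | 2-(benzyloxy)-1-[2,4-bis(benzyloxy)-6-fluorophenyl]ethan-1-one | O=C(COCc1ccccc1)c1c(F)cc(OCc2ccccc2)cc1OCc1ccccc1 | intermediate
17 | (Z)-{[2-(benzyloxy)-1-[2,4-bis(benzyloxy)-6-fluorophenyl]ethenyl]oxy}trimethylsilane | C[Si](C)(C)O/C(=C\OCc1ccccc1)c1c(F)cc(OCc2ccccc2)cc1OCc1ccccc1 | intermediate
18 | 3-(benzyloxy)-4-methoxybenzaldehyde | COc1ccc(C=O)cc1OCc1ccccc1 | starting material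
19 | (2S,3R)-2-(benzyloxy)-1-[2,4-bis(benzyloxy)-6-fluorophenyl]-3-[3-(benzyloxy)-4-methoxyphenyl]-3-[(trimethylsilyl)oxy]propan-1-one (syn) | O=C(c1c(F)cc(OCc2ccccc2)cc1OCc1ccccc1)[C@@H](OCc1ccccc1)[C@H](O[Si](C)(C)C)c1ccc(OC)c(OCc2ccccc2)c1 | intermediate
20 | (2R,3S)-3,5,7-tris(benzyloxy)-2-[3-(benzyloxy)-4-methoxyphenyl]-2,3-dihydro-4H-chromen-4-one (2,3-cis) | O=C1[C@@H](OCc2ccccc2)[C@@H](c2ccc(OC)c(OCc3ccccc3)c2)Oc2cc(OCc3ccccc3)cc(OCc3ccccc3)c21 | intermediate
21 | (2R,3R)-3,5,7-tris(benzyloxy)-2-[3-(benzyloxy)-4-methoxyphenyl]-2,3-dihydro-4H-chromen-4-one (2,3-trans) | O=C1[C@H](OCc2ccccc2)[C@@H](c2ccc(OC)c(OCc3ccccc3)c2)Oc2cc(OCc3ccccc3)cc(OCc3ccccc3)c21 | intermediate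
22 | (2R,3S,4R)-3,5,7-tris(benzyloxy)-2-[3-(benzyloxy)-4-methoxyphenyl]-3,4-dihydro-2H-chromen-4-ol | O[C@@H]1c2c(OCc3ccccc3)cc(OCc3ccccc3)cc2O[C@H](c2ccc(OC)c(OCc3ccccc3)c2)[C@H]1OCc1ccccc1 | intermediate
23 | 4′-O-methyl-(+)-catechin, (2R,3S)-2-(3-hydroxy-4-methoxyphenyl)-3,4-dihydro-2H-chromene-3,5,7-triol | COc1ccc([C@H]2Oc3cc(O)cc(O)c3C[C@@H]2O)cc1O | intermediate
24 | (−)-fisetinidol-(4α→8)-4′-O-methyl-(+)-catechin (upper unit 2R,3S,4S; lower unit 2R,3S) | COc1ccc([C@H]2Oc3c(c(O)cc(O)c3[C@@H]3c4ccc(O)cc4O[C@H](c4ccc(O)c(O)c4)[C@H]3O)C[C@@H]2O)cc1O | intermediate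
25 | (−)-fisetinidol-(4α→8)-[(−)-fisetinidol-(4α→6)]-4′-O-methyl-(+)-catechin (both upper units 2R,3S,4S; lower unit 2R,3S) | COc1ccc([C@H]2Oc3c(c(O)c([C@@H]4c5ccc(O)cc5O[C@H](c5ccc(O)c(O)c5)[C@H]4O)c(O)c3[C@@H]3c4ccc(O)cc4O[C@H](c4ccc(O)c(O)c4)[C@H]3O)C[C@@H]2O)cc1O | target

**Count and risks**

Total step count: 13. Longest linear sequence: 8 steps (steps 6 to 13).

Steps most likely to fail:

Step 3. The catalyst may not differentiate the aldehyde faces well with this α-alkoxy enol silane and electron-rich aldehyde. The freed C2 alkoxide may also revert by retro-aldol before it closes, and the C3 epimerisation may be accompanied by base-induced opening of the pyranone ring; all of these erode C2. The fallback sets out from aldehyde 6 and returns at silyl aldol 7. An Evans syn-glycolate boron aldol (Bu2BOTf, i-Pr2NEt, CH2Cl2, −78 → 0 °C) of 6 with (S)-4-benzyl-3-[(benzyloxy)acetyl]-1,3-oxazolidin-2-one F1 should give the auxiliary-controlled syn aldol F2. Transamidation (MeNHOMe·HCl, AlMe3) gives the hydroxy Weinreb amide F3, and TMSCl/imidazole gives its silyl ether F4. Addition of the Grignard reagent 3 (THF, −20 → 0 °C, buffered work-up) then forms the C4–C4a bond last and delivers 7, which is closed with CsF as in step 3.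

Step 10. Ring closure onto the more electron-rich, doubly ortho-substituted fluoroarene may be slower than retro-aldol of the liberated alkoxide, so that C2 and C3 scramble. The fallback sets out from Weinreb amide 2 and aldehyde 18 and returns at 21. 1,3,5-Trifluorobenzene is lithiated (n-BuLi, THF, −78 °C) to 2,4,6-trifluorophenyllithium F5 and acylated with 2 to the trifluorophenyl ketone F6. Its enol silane F7 (TMSOTf, Et3N) and 18 give, under the conditions of step 10, the silyl aldol F8. Closure onto a ring that still carries two more fluorines should be fast at low temperature and lead, through the cis isomer F9, to the 5,7-difluoroflavanone F10. The two remaining C–F bonds, para and ortho to the C4 ketone, are then exchanged for benzyloxy groups by SNAr (BnOH, Cs2CO3, DMSO, 20–40 °C), through the 7-benzyloxy-5-fluoro compound F11, to give 21.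

Step 13. Facial selectivity at the cationic C4 may be poor (4β-linked isomers), 11 may self-condense, and the second substitution at C6 may stay incomplete in aqueous acid.

**Further compounds**

F1 | step 3 | (S)-4-benzyl-3-[(benzyloxy)acetyl]-1,3-oxazolidin-2-one | O=C(COCc1ccccc1)N1C(=O)OC[C@@H]1Cc1ccccc1
F2 | step 3 | (S)-4-benzyl-3-[(2S,3R)-2-(benzyloxy)-3-[3,4-bis(benzyloxy)phenyl]-3-hydroxypropanoyl]-1,3-oxazolidin-2-one | O=C([C@@H](OCc1ccccc1)[C@H](O)c1ccc(OCc2ccccc2)c(OCc2ccccc2)c1)N1C(=O)OC[C@@H]1Cc1ccccc1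
F3 | step 3 | (2S,3R)-2-(benzyloxy)-3-[3,4-bis(benzyloxy)phenyl]-3-hydroxy-N-methoxy-N-methylpropanamide | CON(C)C(=O)[C@@H](OCc1ccccc1)[C@H](O)c1ccc(OCc2ccccc2)c(OCc2ccccc2)c1
F4 | step 3 | (2S,3R)-2-(benzyloxy)-3-[3,4-bis(benzyloxy)phenyl]-N-methoxy-N-methyl-3-[(trimethylsilyl)oxy]propanamide | CON(C)C(=O)[C@@H](OCc1ccccc1)[C@H](O[Si](C)(C)C)c1ccc(OCc2ccccc2)c(OCc2ccccc2)c1
F5 | step 10 | 2,4,6-trifluorophenyllithium | [Li]c1c(F)cc(F)cc1F
F6 | step 10 | 2-(benzyloxy)-1-(2,4,6-trifluorophenyl)ethan-1-one | O=C(COCc1ccccc1)c1c(F)cc(F)cc1F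
F7 | step 10 | (Z)-{[2-(benzyloxy)-1-(2,4,6-trifluorophenyl)ethenyl]oxy}trimethylsilane | C[Si](C)(C)O/C(=C\OCc1ccccc1)c1c(F)cc(F)cc1F
F8 | step 10 | (2S,3R)-2-(benzyloxy)-3-[3-(benzyloxy)-4-methoxyphenyl]-1-(2,4,6-trifluorophenyl)-3-[(trimethylsilyl)oxy]propan-1-one | O=C(c1c(F)cc(F)cc1F)[C@@H](OCc1ccccc1)[C@H](O[Si](C)(C)C)c1ccc(OC)c(OCc2ccccc2)c1
F9 | step 10 | (2R,3S)-3-(benzyloxy)-2-[3-(benzyloxy)-4-methoxyphenyl]-5,7-difluoro-2,3-dihydro-4H-chromen-4-one | O=C1[C@@H](OCc2ccccc2)[C@@H](c2ccc(OC)c(OCc3ccccc3)c2)Oc2cc(F)cc(F)c21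
F10 | step 10 | (2R,3R)-3-(benzyloxy)-2-[3-(benzyloxy)-4-methoxyphenyl]-5,7-difluoro-2,3-dihydro-4H-chromen-4-one | O=C1[C@H](OCc2ccccc2)[C@@H](c2ccc(OC)c(OCc3ccccc3)c2)Oc2cc(F)cc(F)c21
F11 | step 10 | (2R,3R)-3,7-bis(benzyloxy)-2-[3-(benzyloxy)-4-methoxyphenyl]-5-fluoro-2,3-dihydro-4H-chromen-4-one | O=C1[C@H](OCc2ccccc2)[C@@H](c2ccc(OC)c(OCc3ccccc3)c2)Oc2cc(OCc3ccccc3)cc(F)c21
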